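**Retrosynthetic overview**
- The strategy rests on ring A, which carries OH at C1, the 2,4-dibromophenoxy group (ring B) at C2, and Br, H, Br, H at C3 to C6. That C3–C6 run is the diene carbon chain C3–C6 of 3,5-dibromo-2-pyrone, and C1–C2 is an alkyne carbon pair.
- C1–OH is traced back to C1–SiMe3 (ipso-borodesilylation, then peroxide oxidation).
- The C2–C3 and C6–C1 bonds are traced back to a (4+2) cycloaddition of silylated aryl ynol ether 10 with pyrone 12, followed by loss of CO2.
- 10 comes from 2,4-dibromophenol via the vinyl ether, the Z-bromovinyl ether and the lithium acetylide; 12 comes from coumalic acid by bromodecarboxylation.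
- Ring order: ring B is bought intact and ring A is built de novo in step 6. The hindered diaryl ether C–O bond is never made by a coupling.

Key step: step 6

Remark: the target is achiral. The only stereo-elements on the route are the Z double bond of 6 and the transient racemic adducts 5 and 13.
Remark: 3,5-dibromo-2-fluorobenzaldehyde, used only in a fallback, is taken to be purchasable.

**Route**

Step 1
Reactants: 1 2,4-dibromophenol; 2 1,2-dibromoethane
Product: 3 2,4-dibromo-1-(2-bromoethoxy)benzene
Conditions: K2CO3, BrCH2CH2Br (5 equiv), MeCN, reflux
Reagents that add atoms: 1,2-dibromoethane (2), BrCCBr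
Why: Williamson ether synthesis, in which the phenoxide of 1 displaces one bromide of 2 by SN2 while the excess of 2 suppresses double alkylation.

Step 2
Reactants: 3 2,4-dibromo-1-(2-bromoethoxy)benzene
Product: 4 2,4-dibromo-1-(ethenyloxy)benzene
Conditions: KOtBu (1.5 equiv), THF, 0 °C → rt
Reagents that add atoms: none
Why: E2 dehydrobromination of a β-aryloxyethyl bromide by a hindered alkoxide is a standard entry to aryl vinyl ethers, and the aryl bromides are inert to KOtBu at this temperature.

Step 3
Reactants: 4 2,4-dibromo-1-(ethenyloxy)benzene
Product: 6 2,4-dibromo-1-{[(Z)-2-bromoethenyl]oxy}benzene, via 1,2-dibromoethyl aryl ether 5 (not isolated)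
Conditions: Br2 (1.0 equiv), CH2Cl2, −78 °C; then iPr2NEt (1.5 equiv), −78 °C → 40 °C
Reagents that add atoms: bromine, BrBr
Why: Electrophilic addition of Br2 to the enol ether double bond (much faster than substitution on the deactivated ring) gives racemic α,β-dibromo ether 5, from which the hindered amine removes a CH2Br proton as the oxygen-activated α-bromide leaves (dehydrobromination), the cis-favoured Z isomer being expected as the main product with its O–CH hydrogen anti to bromine as step 4 requires.

Step 4
Reactants: 6 2,4-dibromo-1-{[(Z)-2-bromoethenyl]oxy}benzene; 7 chlorotrimethylsilane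
Product: 10 [(2,4-dibromophenoxy)ethynyl](trimethyl)silane, via aryloxyacetylene 8 (not isolated), via lithium aryloxyacetylide 9 (not isolated)
Conditions: LiN(iPr)2 (2.05 equiv, added slowly to 6), THF, −78 °C; then Me3SiCl, −78 °C → rt
Reagents that add atoms: chlorotrimethylsilane (7), C[Si](C)(C)Cl; LiN(iPr)2, [Li+].CC(C)[N-]C(C)C, leaves lithium only in intermediate 9
Why: Anti E2 loss of HBr from the Z-bromovinyl ether gives alkyne 8, the second equivalent of amide removes its C(sp)–H (far more acidic than any ring C–H, so with base never in excess ring B should stay untouched), and the acetylide is silylated on carbon by Me3SiCl.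

Step 5
Reactants: 11 coumalic acid
Product: 12 3,5-dibromo-2H-pyran-2-one
Conditions: N-bromosuccinimide (2.5 equiv), LiOAc (cat.), MeCN–H2O, rt
Reagents that add atoms: N-bromosuccinimide, O=C1CCC(=O)N1Br
Why: Electrophilic bromination at C3 together with ipso bromodecarboxylation at C5 (halodecarboxylation of the vinylogous carboxylate) is a known one-pot conversion of coumalic acid into this pyrone.

Step 6
Reactants: 10 [(2,4-dibromophenoxy)ethynyl](trimethyl)silane; 12 3,5-dibromo-2H-pyran-2-one
Product: 14 [3,5-dibromo-2-(2,4-dibromophenoxy)phenyl](trimethyl)silane, via bridged bicyclic lactone 13 (not isolated)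
Conditions: 12 (1.5 equiv), degassed PhMe, sealed tube, 130 °C, − CO2
Reagents that add atoms: none
Why: Proposed new method: the donor oxygen polarises ynol ether 10 so that its silicon-bearing carbon is the nucleophilic terminus, and this carbon attacks the electrophilic C6 of the electron-poor pyrone 12 in an asynchronous inverse-electron-demand (4+2) cycloaddition, the positive charge developing on the oxygen-bearing alkyne carbon being stabilised by the oxygen lone pair and the β C–Si bond before that carbon closes onto C3. The closest known reaction type is the thermal Diels–Alder/retro-Diels–Alder benzannulation of 2-pyrones with silyl- or boryl-substituted alkynes, and the orientation matches that of 3-bromo- and 3,5-dibromo-2-pyrone with vinyl ethers, where the oxygen-bearing carbon also ends up next to C3; what is new is a donor aryloxy group and a silyl group on the same alkyne. Ring A is closed by this intermolecular (4+2) event, which forms the C6–C1 and C2–C3 bonds (target numbering) in one step, and the bridged lactone 13 then loses CO2 by retro-(4+2) cycloreversion to give the benzene ring directly, with no oxidant. No stereocentre survives, since the two bridgeheads of 13 form as a racemate and are flattened on aromatisation. The step needs regioselectivity (aryloxy carbon to C3, silyl carbon to C6), which the oxygen/β-silicon polarisation of 10, the electrophilic C6 of 12 and the preference of the bulky Me3Si group for the C6–H terminus over the C3–Br terminus all favour, and it needs the ynol ether to survive heating, which is plausible because an aryl ynol ether has no β C(sp3)–H for the retro-ene fragmentation to a ketene that limits alkyl ynol ethers.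

Step 7
Reactants: 14 [3,5-dibromo-2-(2,4-dibromophenoxy)phenyl](trimethyl)silane
Product: 17 3,5-dibromo-2-(2,4-dibromophenoxy)phenol, via aryldibromoborane 15 (not isolated), via arylboronic acid 16 (not isolated)
Conditions: BBr3 (2 equiv), CH2Cl2, 0 °C → rt; then aq. NaOH, H2O2 (30%), THF, 0 °C; aq. HCl work-up
Reagents that add atoms: hydrogen peroxide, OO; BBr3, BrB(Br)Br, leaves boron only in intermediates 15 and 16 and bromine only in 15; sodium hydroxide, [Na+].[OH-], gives only the B–OH oxygens of 16
Why: Ipso-borodesilylation (electrophilic aromatic substitution at the silicon-bearing carbon, helped by the β-silicon effect and the ortho aryloxy donor) gives the aryldibromoborane, which is hydrolysed and then oxidised by alkaline hydrogen peroxide with 1,2-shift of the aryl group from boron to oxygen, while diaryl ethers and aryl bromides are inert to both reagents.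

**Compound list**
1 | 2,4-dibromophenol | Oc1ccc(Br)cc1Br | starting material
2 | 1,2-dibromoethane | BrCCBr | starting material
3 | 2,4-dibromo-1-(2-bromoethoxy)benzene | BrCCOc1ccc(Br)cc1Br | intermediate
4 | 2,4-dibromo-1-(ethenyloxy)benzene (2,4-dibromophenyl vinyl ether) | C=COc1ccc(Br)cc1Br | intermediate
5 | 2,4-dibromo-1-(1,2-dibromoethoxy)benzene, racemic, not isolated | BrCC(Br)Oc1ccc(Br)cc1Br | intermediate
6 | 2,4-dibromo-1-{[(Z)-2-bromoethenyl]oxy}benzene | Br/C=C\Oc1ccc(Br)cc1Br | intermediate
7 | chlorotrimethylsilane | C[Si](C)(C)Cl | starting material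
8 | 2,4-dibromo-1-(ethynyloxy)benzene, not isolated | C#COc1ccc(Br)cc1Br | intermediate
9 | lithium (2,4-dibromophenoxy)acetylide, not isolated | [Li]C#COc1ccc(Br)cc1Br | intermediate
10 | [(2,4-dibromophenoxy)ethynyl](trimethyl)silane | C[Si](C)(C)C#COc1ccc(Br)cc1Br | intermediate
11 | coumalic acid (2-oxo-2H-pyran-5-carboxylic acid) | O=C(O)c1ccc(=O)oc1 | starting material
12 | 3,5-dibromo-2H-pyran-2-one | O=c1occ(Br)cc1Br | intermediate
13 | rac-4,7-dibromo-5-(2,4-dibromophenoxy)-6-(trimethylsilyl)-2-oxabicyclo[2.2.2]octa-5,7-dien-3-one, not isolated, one enantiomer drawn | O=C1O[C@@H]2C(Br)=C[C@@]1(Br)C(Oc1ccc(Br)cc1Br)=C2[Si](C)(C)C | intermediate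
14 | [3,5-dibromo-2-(2,4-dibromophenoxy)phenyl](trimethyl)silane | C[Si](C)(C)c1cc(Br)cc(Br)c1Oc1ccc(Br)cc1Br | intermediate
15 | dibromo[3,5-dibromo-2-(2,4-dibromophenoxy)phenyl]borane, not isolated | BrB(Br)c1cc(Br)cc(Br)c1Oc1ccc(Br)cc1Br | intermediate
16 | [3,5-dibromo-2-(2,4-dibromophenoxy)phenyl]boronic acid, not isolated | OB(O)c1cc(Br)cc(Br)c1Oc1ccc(Br)cc1Br | intermediate
17 | 3,5-dibromo-2-(2,4-dibromophenoxy)phenol | Oc1cc(Br)cc(Br)c1Oc1ccc(Br)cc1Br | target

**Step count**
Total steps: 7. Longest linear sequence: 6 (steps 1, 2, 3, 4, 6, 7 from 2,4-dibromophenol); step 5 is a one-step side branch.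

**Steps most likely to fail**

1. Step 6 (proposed new method).
 - What may go wrong: the cycloaddition may be slower than thermal oligomerisation of the ynol ether, the partners may stop at an open-chain conjugate adduct, or the alkyne may add in the reverse orientation.
 - Fallback (known chemistry): it sets out from 1 and comes back to the route at 17. Phenol 1 and 3,5-dibromo-2-fluorobenzaldehyde are joined by SNAr (K2CO3, DMF, 100 °C; the ortho formyl group activates fluoride displacement) to give 3,5-dibromo-2-(2,4-dibromophenoxy)benzaldehyde F1. Baeyer–Villiger (Dakin-type) oxidation with mCPBA in CH2Cl2 should move the ortho-oxygenated aryl group to oxygen and give 3,5-dibromo-2-(2,4-dibromophenoxy)phenyl formate F2. Methanolysis (K2CO3, MeOH) then releases 17.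

2. Step 7.
 - What may go wrong: ipso attack of BBr3 on the hindered, doubly brominated ring may be sluggish, adventitious HBr may cause protodesilylation, or the aryldibromoborane may go on to borylate ring B intramolecularly.
 - Fallback: it sets out from 14 and comes back at 16. Ipso-iododesilylation with ICl (CH2Cl2, 0 °C) should give 1,5-dibromo-2-(2,4-dibromophenoxy)-3-iodobenzene F3. Selective iodine–magnesium exchange with iPrMgCl·LiCl (THF, −40 °C; iodide exchanges much faster than bromide, and no halogen sits ortho to the new C–Mg bond) gives [3,5-dibromo-2-(2,4-dibromophenoxy)phenyl]magnesium chloride F4. Trapping with B(OMe)3 gives dimethyl [3,5-dibromo-2-(2,4-dibromophenoxy)phenyl]boronate F5. Aqueous hydrolysis of F5 gives 16, which is oxidised to 17 with alkaline H2O2 as in step 7.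

3. Step 4.
 - What may go wrong: LiN(iPr)2 may deprotonate ring B at the C–H flanked by two bromines, leading to ring silylation, halogen migration or aryne formation.
 - Fallback: it sets out from 6 and comes back at 10, with no amide base at any stage. Alkoxide E2 elimination (KOtBu, THF, −40 °C → 0 °C) gives alkyne 8, kept cold in solution. 8 is then silylated on carbon without an organometallic, using N,O-bis(trimethylsilyl)acetamide and catalytic tetramethylammonium pivalate in MeCN (carboxylate-catalysed silylation of terminal alkynes), to give 10.

**Further compounds**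
F1 | step 6 | 3,5-dibromo-2-(2,4-dibromophenoxy)benzaldehyde | O=Cc1cc(Br)cc(Br)c1Oc1ccc(Br)cc1Br
F2 | step 6 | 3,5-dibromo-2-(2,4-dibromophenoxy)phenyl formate | O=COc1cc(Br)cc(Br)c1Oc1ccc(Br)cc1Br
F3 | step 7 | 1,5-dibromo-2-(2,4-dibromophenoxy)-3-iodobenzene | Ic1cc(Br)cc(Br)c1Oc1ccc(Br)cc1Br
F4 | step 7 | [3,5-dibromo-2-(2,4-dibromophenoxy)phenyl]magnesium chloride | Cl[Mg]c1cc(Br)cc(Br)c1Oc1ccc(Br)cc1Br
F5 | step 7 | dimethyl [3,5-dibromo-2-(2,4-dibromophenoxy)phenyl]boronate | COB(OC)c1cc(Br)cc(Br)c1Oc1ccc(Br)cc1Br
F0 | step 4 | none | none
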